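Watch the partner.

| setting | Wednesday's | Thursday's | Tuesday's | Sunday's | noon | midnight |
|---|---|---|---|---|---|---|
| left-handed substrate | 0.25 M | 0.25 M | 0.25 M | 0.25 M | 0.25 M | 0.25 M |
| right-handed substrate | 0.25 M | 0.25 M | 0.25 M | 0.25 M | 0.25 M | 0.25 M |
| partner | 0.275 M (in portions, 3) | 0.275 M (in portions, 3) | 0.275 M (in portions, 3) | 0.78 M (in portions, 3) | 1.20 M | 0.275 M (in portions, 3) |
| free catalyst | 12 mM | 12 mM | 12 mM | 12 mM | 12 mM | 12 mM |
| added ligand | 33 mM | 35 mM | 47 mM | 48 mM | 30 mM | 48 mM |
| remark | run made earlier; portions every 2.0 min | run made earlier; portions every 2.0 min | run made earlier; portions every 2.0 min | run made earlier; portions every 2.0 min | everything together at the start | the portions of partner follow each other after 2.0 min, the first at the start |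
| time |  |  |  |  | 30 min | 30 min |

| Wednesday's: time / min | Wednesday's: left-handed product / % | Thursday's: time / min | Thursday's: left-handed product / % | Tuesday's: time / min | Tuesday's: left-handed product / % | Sunday's: time / min | Sunday's: left-handed product / % |
|---|---|---|---|---|---|---|---|
| 3.00 | 0.9 | 3.00 | 2.2 | 1.33 | 0.2 | 3.00 | 4.7 |
| 6.00 | 4.4 | 6.00 | 3.8 | 2.50 | 0.8 | 6.00 | 9.7 |
| 10.0 | 5.9 | 10.0 | 8.0 | 4.00 | 0.1 | 10.0 | 15.4 |
| 12.0 | 8.3 | 12.0 | 6.5 | 8.00 | 5.4 | 12.0 | 17.8 |
| 15.0 | 9.4 | 15.0 | 8.9 | 15.0 | 8.9 | 15.0 | 21.9 |

(each reading ± 1 percentage point)

- free catalyst is single-handed; left-handed substrate and right-handed substrate are mirror images of each other, charged as a racemate, each of them at the stated concentration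

1. which one finishes higher in amount of left-handed product, in percent of the left-handed substrate and right-handed substrate together charged ("neither" within 2 percentage points) (noon / midnight / neither)
2. amount of left-handed product at the end, in percent of the left-handed substrate and right-handed substrate together charged, noon
3. amount of left-handed product at the end, in percent of the left-handed substrate and right-handed substrate together charged, midnight

I turn the settings one at a time, starting with partner. By hand, if each turn of the catalyst takes up partner, the left-handed substrate falls pseudo-first-order while [partner] stays near its charge, and the rate integrates in closed form: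

θ = k·[partner]·t

left-handed product = ceiling − ceiling·e^(−θ)

The ceiling is 50.0 %, the left-handed substrate's share of the charge. Sunday's reading at 15.0 min gives 0.0493 /M/min, and this is k, the dose constant, the fall in ln[left-handed substrate] per M of partner per minute. Tuesday's reading, at 0.275 M of partner against Sunday's 0.78 M, gives 0.0475 /M/min, so the dose form holds within the scatter.

Next, ligand. By hand, ligand holding catalyst slows the flask, but Wednesday's reads 9.4 % at 33 mM and Tuesday's reads 8.9 % at 47 mM, a gap of 0.5 percentage points against a scatter of 1 point. So I carry k to noon's 30 mM, just outside that range.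

Then portions. They hold the charge back by 2.0 min on average, a loss of 6.67 % of the dose over 30 min, so I let it pass.

Last, time. θ grows with t, but partner is used along the way, so for midnight I also reckon with the mean partner, the charge less half of what the full-charge line uses:

noon: θ = 1.77, product 41.5 %

midnight, full charge: θ = 0.406, product 16.7 %

midnight, mean partner: θ = 0.345, product 14.6 %

The forecast names noon, with 37 % (28 % to 44 %) and 13.5 % (11 % to 17 %), holding that “left-handed product formation depends on partner”. Both its numbers stand below mine.

The flask gives 41.1 % at noon and 13.5 % at midnight, so noon finishes higher.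

    partner + free catalyst + left-handed substrate → free catalyst + left-handed product (k = 0.140 /M²/s)
    partner + free catalyst + right-handed substrate → free catalyst + right-handed product (k = 0.00920 /M²/s)
    free catalyst + added ligand ⇌ idle complex (K = 26.0 /M, k = 0.0120 /M/s)
    free catalyst → spent catalyst (k = 4.20 × 10⁻⁷ /s)
    2 free catalyst ⇌ resting dimer (K = 110 /M, k = 0.0460 /M/s)

Partner is the main reason: with the difference in partner taken out, noon falls from 41.1 % to 15.6 %, against the 16.7 % that my full-charge line gives for θ of 0.406. The step to right-handed product makes no difference to noon's left-handed product, though right-handed product reaches 5.35 % by 30.0 min. With 0.17 M of partner in the midnight recipe, the mean-partner dose gives 9.48 %, and that neighbour flask gives 8.77 %.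

The runs are simulated for an exercise.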